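**Plan**

- Enabling feature: the benzene ring is a hexasubstituted phloroglucinol whose three ring oxygens (OH, OH, OMe) alternate with three carbon substituents (pyranonyl‑CH2, prenyl, acyl). A ketene carbonyl (→ free OH), a siloxyalkyne (→ O–Si and prenyl) and a 1‑methoxyvinyl group (→ OMe and the one C–H) write this pattern in a single annulation.
- Retrosynthesis, late cuts: remove the TIPS and SEM groups, then cut the aryl–C(=O) bond back to the phenol ester of (R)‑2‑methylbutanoic acid. Then cut four ring bonds at once, C(OH)–C(prenyl), C(OSi)–C(bridge), C(bridge)–C(OMe) and C(OH)–C(H), to give an α‑diazo ketone on the pyranone side chain and a prenyl siloxyalkyne.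
- Retrosynthesis, early cuts: the diazo ketone is cut at C(=O)–vinyl (Weinreb amide), at pyranone C3–CH2 (Michael addition) and in the pyranone ring (3‑pentanone plus malonyl dichloride). The alkyne comes from methyl 4‑methylpent‑3‑enoate by one‑carbon homologation.
- Forward order: the pyranone ring is made first (step 1) and its C3 chain is grown to the diazo ketone (steps 2–5). The benzene ring is then built on the bridge carbon (step 7) and acylated last (steps 8–9); step 10 frees the hydroxyls.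
- Stereochemistry: the single (R) centre is bought with (R)‑2‑methylbutanoic acid and enters in step 8. The steps after it (carbodiimide esterification, photochemical acyl shift, buffered fluoride) should not enolise it.

Key step: step 7

Assumption: the stereocentre of the target SMILES is read as (R); (R)‑2‑methylbutanoic acid, LiN(SiMe3)2 and lithium 2,2,6,6‑tetramethylpiperidide are taken as purchased reagents.

**Route**

Step 1
Reactants: 1 3‑pentanone; 2 malonyl dichloride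
Product: 3 6‑ethyl‑4‑hydroxy‑5‑methyl‑2H‑pyran‑2‑one
Conditions: 1 (2 equiv), 2, CH2Cl2, 0 → 40 °C, N2 sweep
Reagents that add atoms: none
Why: Malonyl dichloride condensation with an enolisable ketone: C‑acylation of the ketone enol and then O‑acylation of the new enol close the lactone to the 4‑hydroxy‑2‑pyranone, and the symmetrical ketone can give only the 6‑ethyl‑5‑methyl pattern.

Step 2
Reactants: 3 6‑ethyl‑4‑hydroxy‑5‑methyl‑2H‑pyran‑2‑one; 4 N‑methoxy‑N‑methylacrylamide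
Product: 5 3‑(6‑ethyl‑4‑hydroxy‑5‑methyl‑2‑oxo‑2H‑pyran‑3‑yl)‑N‑methoxy‑N‑methylpropanamide
Conditions: 4 (1.5 equiv), Et3N (0.5 equiv), MeCN–H2O, 80 °C
Reagents that add atoms: none
Why: Base‑catalysed Michael addition: the pyranone is a vinylogous carboxylic acid whose anion reacts at C3, its only nucleophilic carbon, with acrylic acceptors as 4‑hydroxycoumarins and cyclic 1,3‑diones do, and the more hindered mono‑adduct should take up a second acceptor far more slowly.

Step 3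
Reactants: 5 3‑(6‑ethyl‑4‑hydroxy‑5‑methyl‑2‑oxo‑2H‑pyran‑3‑yl)‑N‑methoxy‑N‑methylpropanamide
Product: 6 3‑(6‑ethyl‑5‑methyl‑2‑oxo‑4‑{[2‑(trimethylsilyl)ethoxy]methoxy}‑2H‑pyran‑3‑yl)‑N‑methoxy‑N‑methylpropanamide
Conditions: SEMCl, iPr2NEt, CH2Cl2, 0 → 20 °C
Reagents that add atoms: 2‑(trimethylsilyl)ethoxymethyl chloride (SEMCl), C[Si](C)(C)CCOCCl
Why: Williamson‑type O‑alkylation of the vinylogous acid by a hard chloromethyl ether under amine base should go to the 4‑oxygen and keep the 2‑pyranone, masking the acidic OH that would otherwise quench the organolithium, the ketene and the ynol ether.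

Step 4
Reactants: 6 3‑(6‑ethyl‑5‑methyl‑2‑oxo‑4‑{[2‑(trimethylsilyl)ethoxy]methoxy}‑2H‑pyran‑3‑yl)‑N‑methoxy‑N‑methylpropanamide
Product: 8 6‑ethyl‑3‑(4‑methoxy‑3‑oxopent‑4‑en‑1‑yl)‑5‑methyl‑4‑{[2‑(trimethylsilyl)ethoxy]methoxy}‑2H‑pyran‑2‑one, via lithium alkoxide adduct 7 (not isolated)
Conditions: CH2=C(OMe)Li (methyl vinyl ether, t‑BuLi, THF, −78 → 0 °C), then 6, THF, −78 °C; AcOH, −78 °C, then aq. NaHCO3
Reagents that add atoms: 1‑methoxyvinyllithium, [Li]C(=C)OC (made in the flask from methyl vinyl ether, COC=C, and t‑BuLi)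
Why: Weinreb ketone synthesis: the vinyllithium adds once to the N‑methoxy‑N‑methylamide to give chelated adduct 7, which holds until the quench, while the 4‑alkoxy‑2‑pyranone carbonyl (a vinylogous carbonate) is far less electrophilic at −78 °C, and the buffered quench spares the enol ether.

Step 5
Reactants: 8 6‑ethyl‑3‑(4‑methoxy‑3‑oxopent‑4‑en‑1‑yl)‑5‑methyl‑4‑{[2‑(trimethylsilyl)ethoxy]methoxy}‑2H‑pyran‑2‑one
Product: 11 3‑(2‑diazo‑4‑methoxy‑3‑oxopent‑4‑en‑1‑yl)‑6‑ethyl‑5‑methyl‑4‑{[2‑(trimethylsilyl)ethoxy]methoxy}‑2H‑pyran‑2‑one, via lithium enolate 9 (not isolated), via trifluoroacetyl diketone 10 (not isolated)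
Conditions: LiN(SiMe3)2, THF, −78 °C; CF3CO2CH2CF3; AcOH quench, 10 used crude; MsN3, Et3N, H2O (1 equiv), MeCN, 20 °C
Reagents that add atoms: methanesulfonyl azide, CS(=O)(=O)N=[N+]=[N-] (both diazo nitrogens); 2,2,2‑trifluoroethyl trifluoroacetate, FC(F)(F)COC(=O)C(F)(F)F (its trifluoroacetyl group is carried only by 10, not by 11)
Why: Detrifluoroacetylative (deacylative, Regitz‑type) diazo transfer: kinetic enolisation at the only enolisable α‑carbon and C‑trifluoroacetylation give the activated diketone 10, which takes the diazo group from the sulfonyl azide and sheds the trifluoroacetyl group as the N‑acylsulfonamide, the standard way to α'‑diazo enones that direct transfer to a simple ketone does not reach.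

Step 6
Reactants: 12 methyl 4‑methylpent‑3‑enoate
Product: 15 triisopropyl[(5‑methylhex‑4‑en‑1‑yn‑1‑yl)oxy]silane, via dibromo enolate 13 (not isolated), via lithium ynolate 14 (not isolated)
Conditions: CH2Br2, lithium 2,2,6,6‑tetramethylpiperidide, THF, −78 °C, then 12; LiN(SiMe3)2; n‑BuLi, −78 → 0 °C; TIPSCl, −78 → 20 °C
Reagents that add atoms: dibromomethane, BrCBr (one alkyne carbon); chlorotriisopropylsilane (TIPSCl), CC(C)[Si](Cl)(C(C)C)C(C)C
Why: Kowalski ester homologation: LiCHBr2 adds to the ester, the derived dibromo enolate 13 undergoes Br/Li exchange and a carbenoid 1,2‑shift to ynolate 14, and the bulky silyl chloride should silylate 14 on oxygen (siloxyalkyne, not silylketene), with addition of the ester to preformed LiCHBr2 at −78 °C keeping the β,γ‑unsaturated ester from being deprotonated.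

Step 7
Reactants: 11 3‑(2‑diazo‑4‑methoxy‑3‑oxopent‑4‑en‑1‑yl)‑6‑ethyl‑5‑methyl‑4‑{[2‑(trimethylsilyl)ethoxy]methoxy}‑2H‑pyran‑2‑one; 15 triisopropyl[(5‑methylhex‑4‑en‑1‑yn‑1‑yl)oxy]silane
Product: 20 6‑ethyl‑3‑{[4‑hydroxy‑6‑methoxy‑3‑(3‑methylbut‑2‑en‑1‑yl)‑2‑(triisopropylsilyloxy)phenyl]methyl}‑5‑methyl‑4‑{[2‑(trimethylsilyl)ethoxy]methoxy}‑2H‑pyran‑2‑one, via vinylketene 16 (not isolated), via vinylcyclobutenone 17 (not isolated), via dienylketene 18 (not isolated), via cyclohexadienone 19 (not isolated)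
Conditions: 15 (2 equiv), hν (390–440 nm LED), degassed ClCH2CH2Cl, 20 °C; then 80 °C in the dark
Reagents that add atoms: none
Why: Excitation of the diazo chromophore expels N2 with 1,2‑shift of the 1‑methoxyvinyl group from the carbonyl carbon to the diazo carbon (photochemical Wolff rearrangement, which makes the C(bridge)–C(OMe) bond) and gives vinylketene 16. The electron‑rich siloxyalkyne adds to the ketene in a (2+2) cycloaddition, its prenyl‑bearing carbon bonding to the ketene carbonyl carbon and its oxygen‑bearing carbon to the bridge‑bearing carbon, to give 4‑vinylcyclobutenone 17. On warming, 17 opens by four‑electron electrocyclic cleavage to dienylketene 18, which closes the six‑membered carbocycle by thermal six‑electron (disrotatory) electrocyclisation between the ketene carbon and the vinyl CH2 and enolises through dienone 19 to phenol 20. This is the diazo ketone/siloxyalkyne form of the Danheiser benzannulation. No stereocentre is formed; the regiochemistry follows from the polarisation of the ynol ether, so the free OH (ketene carbonyl), the O–Si (alkyne), the OMe (vinyl group), the prenyl group between two oxygens and the single ring C–H each fall on a fixed position. The step needs the Wolff shift to win over the 1,2‑hydrogen shift from the bridge CH2, which direct, metal‑free photolysis should favour; the long wavelength is chosen so that only the diazo ketone absorbs and the SEM‑protected pyranone stays dark, and excess alkyne keeps the ketene from acylating the product phenol.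

Step 8
Reactants: 20 6‑ethyl‑3‑{[4‑hydroxy‑6‑methoxy‑3‑(3‑methylbut‑2‑en‑1‑yl)‑2‑(triisopropylsilyloxy)phenyl]methyl}‑5‑methyl‑4‑{[2‑(trimethylsilyl)ethoxy]methoxy}‑2H‑pyran‑2‑one; 21 (R)‑2‑methylbutanoic acid
Product: 22 4‑[(6‑ethyl‑5‑methyl‑2‑oxo‑4‑{[2‑(trimethylsilyl)ethoxy]methoxy}‑2H‑pyran‑3‑yl)methyl]‑5‑methoxy‑2‑(3‑methylbut‑2‑en‑1‑yl)‑3‑(triisopropylsilyloxy)phenyl (2R)‑2‑methylbutanoate
Conditions: 21 (1.3 equiv), EDC, DMAP (0.2 equiv), CH2Cl2, 0 → 20 °C
Reagents that add atoms: none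
Why: Steglich esterification: the carbodiimide‑activated acid is passed by DMAP to the only free hydroxyl of 20, and a simple α‑alkyl acid is not expected to enolise or form a ketene under these conditions, so the (R) centre is carried over unchanged.

Step 9
Reactants: 22 4‑[(6‑ethyl‑5‑methyl‑2‑oxo‑4‑{[2‑(trimethylsilyl)ethoxy]methoxy}‑2H‑pyran‑3‑yl)methyl]‑5‑methoxy‑2‑(3‑methylbut‑2‑en‑1‑yl)‑3‑(triisopropylsilyloxy)phenyl (2R)‑2‑methylbutanoate
Product: 23 6‑ethyl‑3‑{[4‑hydroxy‑6‑methoxy‑5‑[(2R)‑2‑methylbutanoyl]‑3‑(3‑methylbut‑2‑en‑1‑yl)‑2‑(triisopropylsilyloxy)phenyl]methyl}‑5‑methyl‑4‑{[2‑(trimethylsilyl)ethoxy]methoxy}‑2H‑pyran‑2‑one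
Conditions: hν (254 nm, quartz), degassed cyclohexane, 20 °C, dilute
Reagents that add atoms: none
Why: Photo‑Fries rearrangement: excitation of the aryl ester homolyses the ArO–acyl bond and the caged acyl/aryloxyl pair recombines at the only unsubstituted ortho carbon (the other ortho and the para positions are quaternary) without touching the α‑stereocentre; the hydrogen‑bonded ortho‑hydroxy ketone formed should be photostable, and the known reversible photochemical ring opening of 2‑pyranones should leave the pyranone intact in a non‑nucleophilic solvent.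

Step 10
Reactants: 23 6‑ethyl‑3‑{[4‑hydroxy‑6‑methoxy‑5‑[(2R)‑2‑methylbutanoyl]‑3‑(3‑methylbut‑2‑en‑1‑yl)‑2‑(triisopropylsilyloxy)phenyl]methyl}‑5‑methyl‑4‑{[2‑(trimethylsilyl)ethoxy]methoxy}‑2H‑pyran‑2‑one
Product: 24 3‑{[2,4‑dihydroxy‑6‑methoxy‑5‑[(2R)‑2‑methylbutanoyl]‑3‑(3‑methylbut‑2‑en‑1‑yl)phenyl]methyl}‑6‑ethyl‑4‑hydroxy‑5‑methyl‑2H‑pyran‑2‑one (CNP0233274.1)
Conditions: Bu4NF (3 equiv), AcOH (3 equiv), THF, 0 → 40 °C
Reagents that add atoms: none
Why: Fluoride‑mediated desilylation: fluoride cleaves the aryl O–Si bond of the TIPS ether and attacks the silicon of the SEM group, which fragments by β‑elimination to release the acidic pyranone hydroxyl, while the acetic acid buffer keeps the medium from enolising the α‑branched ketone, so the (R) centre should be retained.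

**Compound list**

1 | 3‑pentanone | CCC(=O)CC | starting material
2 | malonyl dichloride | ClC(=O)CC(Cl)=O | starting material
3 | 6‑ethyl‑4‑hydroxy‑5‑methyl‑2H‑pyran‑2‑one | CCc1oc(=O)cc(O)c1C | intermediate
4 | N‑methoxy‑N‑methylacrylamide | C=CC(=O)N(C)OC | starting material
5 | 3‑(6‑ethyl‑4‑hydroxy‑5‑methyl‑2‑oxo‑2H‑pyran‑3‑yl)‑N‑methoxy‑N‑methylpropanamide | CCc1oc(=O)c(CCC(=O)N(C)OC)c(O)c1C | intermediate
6 | 3‑(6‑ethyl‑5‑methyl‑2‑oxo‑4‑{[2‑(trimethylsilyl)ethoxy]methoxy}‑2H‑pyran‑3‑yl)‑N‑methoxy‑N‑methylpropanamide | CCc1oc(=O)c(CCC(=O)N(C)OC)c(OCOCC[Si](C)(C)C)c1C | intermediate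
7 | lithium alkoxide adduct of 6 (former amide carbon bearing OLi, N(OMe)Me, 1‑methoxyvinyl and the CH2CH2‑pyranonyl chain; racemic) | CCc1oc(=O)c(CCC(O[Li])(C(=C)OC)N(C)OC)c(OCOCC[Si](C)(C)C)c1C | intermediate, not isolated
8 | 6‑ethyl‑3‑(4‑methoxy‑3‑oxopent‑4‑en‑1‑yl)‑5‑methyl‑4‑{[2‑(trimethylsilyl)ethoxy]methoxy}‑2H‑pyran‑2‑one | CCc1oc(=O)c(CCC(=O)C(=C)OC)c(OCOCC[Si](C)(C)C)c1C | intermediate
9 | lithium enolate of 8, formed at the chain CH2 next to the ketone | CCc1oc(=O)c(CC=C(O[Li])C(=C)OC)c(OCOCC[Si](C)(C)C)c1C | intermediate, not isolated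
10 | 6‑ethyl‑3‑[4‑methoxy‑3‑oxo‑2‑(trifluoroacetyl)pent‑4‑en‑1‑yl]‑5‑methyl‑4‑{[2‑(trimethylsilyl)ethoxy]methoxy}‑2H‑pyran‑2‑one (racemic, enolised) | CCc1oc(=O)c(CC(C(=O)C(F)(F)F)C(=O)C(=C)OC)c(OCOCC[Si](C)(C)C)c1C | intermediate, not isolated
11 | 3‑(2‑diazo‑4‑methoxy‑3‑oxopent‑4‑en‑1‑yl)‑6‑ethyl‑5‑methyl‑4‑{[2‑(trimethylsilyl)ethoxy]methoxy}‑2H‑pyran‑2‑one | CCc1oc(=O)c(CC(=[N+]=[N-])C(=O)C(OC)=C)c(OCOCC[Si](C)(C)C)c1C | intermediate
12 | methyl 4‑methylpent‑3‑enoate | COC(=O)CC=C(C)C | starting material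
13 | lithium 1,1‑dibromo‑5‑methylhexa‑1,4‑dien‑2‑olate | [Li]OC(CC=C(C)C)=C(Br)Br | intermediate, not isolated
14 | lithium 5‑methylhex‑4‑en‑1‑yn‑1‑olate | [Li]OC#CCC=C(C)C | intermediate, not isolated
15 | triisopropyl[(5‑methylhex‑4‑en‑1‑yn‑1‑yl)oxy]silane | CC(C)=CCC#CO[Si](C(C)C)(C(C)C)C(C)C | intermediate
16 | 6‑ethyl‑3‑[2‑(1‑methoxyethenyl)‑3‑oxoprop‑2‑en‑1‑yl]‑5‑methyl‑4‑{[2‑(trimethylsilyl)ethoxy]methoxy}‑2H‑pyran‑2‑one (the vinylketene O=C=C(CH2‑pyranonyl)–C(OMe)=CH2) | CCc1oc(=O)c(CC(=C=O)C(OC)=C)c(OCOCC[Si](C)(C)C)c1C | intermediate, not isolated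
17 | 6‑ethyl‑3‑{[1‑(1‑methoxyethenyl)‑3‑(3‑methylbut‑2‑en‑1‑yl)‑4‑oxo‑2‑(triisopropylsilyloxy)cyclobut‑2‑en‑1‑yl]methyl}‑5‑methyl‑4‑{[2‑(trimethylsilyl)ethoxy]methoxy}‑2H‑pyran‑2‑one (racemic) | CCc1oc(=O)c(CC2(C(OC)=C)C(=O)C(CC=C(C)C)=C2O[Si](C(C)C)(C(C)C)C(C)C)c(OCOCC[Si](C)(C)C)c1C | intermediate, not isolated
18 | dienylketene O=C=C(prenyl)–C(OTIPS)=C(CH2‑pyranonyl)–C(OMe)=CH2, ketene and methoxyvinyl groups cis on the central double bond | CCc1oc(=O)c(C/C(C(OC)=C)=C(O[Si](C(C)C)(C(C)C)C(C)C)/C(CC=C(C)C)=C=O)c(OCOCC[Si](C)(C)C)c1C | intermediate, not isolated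
19 | 6‑ethyl‑3‑{[2‑methoxy‑5‑(3‑methylbut‑2‑en‑1‑yl)‑4‑oxo‑6‑(triisopropylsilyloxy)cyclohexa‑1,5‑dien‑1‑yl]methyl}‑5‑methyl‑4‑{[2‑(trimethylsilyl)ethoxy]methoxy}‑2H‑pyran‑2‑one (keto tautomer of 20) | CCc1oc(=O)c(CC2=C(OC)CC(=O)C(CC=C(C)C)=C2O[Si](C(C)C)(C(C)C)C(C)C)c(OCOCC[Si](C)(C)C)c1C | intermediate, not isolated
20 | 6‑ethyl‑3‑{[4‑hydroxy‑6‑methoxy‑3‑(3‑methylbut‑2‑en‑1‑yl)‑2‑(triisopropylsilyloxy)phenyl]methyl}‑5‑methyl‑4‑{[2‑(trimethylsilyl)ethoxy]methoxy}‑2H‑pyran‑2‑one | CCc1oc(=O)c(Cc2c(O[Si](C(C)C)(C(C)C)C(C)C)c(CC=C(C)C)c(O)cc2OC)c(OCOCC[Si](C)(C)C)c1C | intermediate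
21 | (R)‑2‑methylbutanoic acid | CC[C@@H](C)C(=O)O | starting material
22 | 4‑[(6‑ethyl‑5‑methyl‑2‑oxo‑4‑{[2‑(trimethylsilyl)ethoxy]methoxy}‑2H‑pyran‑3‑yl)methyl]‑5‑methoxy‑2‑(3‑methylbut‑2‑en‑1‑yl)‑3‑(triisopropylsilyloxy)phenyl (2R)‑2‑methylbutanoate | CCc1oc(=O)c(Cc2c(O[Si](C(C)C)(C(C)C)C(C)C)c(CC=C(C)C)c(OC(=O)[C@H](C)CC)cc2OC)c(OCOCC[Si](C)(C)C)c1C | intermediate
23 | 6‑ethyl‑3‑{[4‑hydroxy‑6‑methoxy‑5‑[(2R)‑2‑methylbutanoyl]‑3‑(3‑methylbut‑2‑en‑1‑yl)‑2‑(triisopropylsilyloxy)phenyl]methyl}‑5‑methyl‑4‑{[2‑(trimethylsilyl)ethoxy]methoxy}‑2H‑pyran‑2‑one | CCc1oc(=O)c(Cc2c(O[Si](C(C)C)(C(C)C)C(C)C)c(CC=C(C)C)c(O)c(C(=O)[C@H](C)CC)c2OC)c(OCOCC[Si](C)(C)C)c1C | intermediate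
24 | 3‑{[2,4‑dihydroxy‑6‑methoxy‑5‑[(2R)‑2‑methylbutanoyl]‑3‑(3‑methylbut‑2‑en‑1‑yl)phenyl]methyl}‑6‑ethyl‑4‑hydroxy‑5‑methyl‑2H‑pyran‑2‑one | CCc1oc(=O)c(Cc2c(O)c(CC=C(C)C)c(O)c(C(=O)[C@H](C)CC)c2OC)c(O)c1C | target

**Step count and risks**

Total steps: 10. Longest linear sequence: 9 steps (steps 1–5 and 7–10); the alkyne branch (step 6) joins at step 7.

Steps most likely to fail:

1. Step 7 (benzannulation). The carbene may take a 1,2‑hydrogen shift from the bridge CH2 instead of the Wolff shift, or the vinylketene may dimerise or acylate the product phenol before it meets the alkyne. Fallback, setting out from pyranone 3 and acid 21 and coming back at target 24: the methylene bridge is made last by joining two preformed rings, the classical Mannich/quinone‑methide coupling of pyranone–phloroglucinol natural products. Acid 21 is converted with (COCl)2 and catalytic DMF into (R)‑2‑methylbutanoyl chloride F1, which acylates 5‑methoxyresorcinol (AlCl3, CH2Cl2–PhNO2, 0 °C) to (2R)‑1‑(2,4‑dihydroxy‑6‑methoxyphenyl)‑2‑methylbutan‑1‑one F2. C‑Prenylation between the two hydroxyls (prenyl bromide, aq. KOH, 0 °C) should give (2R)‑1‑[2,4‑dihydroxy‑6‑methoxy‑3‑(3‑methylbut‑2‑en‑1‑yl)phenyl]‑2‑methylbutan‑1‑one F3. Pyranone 3 and N,N‑dimethylmethyleneiminium iodide give the Mannich base 3‑[(dimethylamino)methyl]‑6‑ethyl‑4‑hydroxy‑5‑methyl‑2H‑pyran‑2‑one F4. Warmed with F3 (MeCN, 50 °C), F4 loses dimethylamine and alkylates the one open ring carbon of F3, which should give 24 directly.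

2. Step 9 (photochemical acyl shift). The pyranone, which absorbs more strongly and at longer wavelength than the aryl ester, may act as an inner filter or energy sink, so that the ester is not excited or the pyranone ring is degraded; escape of the radical pair from the solvent cage would only return phenol 20. Fallback, setting out from phenol 20 and coming back at target 24: a ground‑state ortho acylation replaces the ester and its photolysis. Phenol 20 is turned into its titanium phenoxide with TiCl4 (CH2Cl2, −78 °C) and treated with (R)‑2‑methylbutanoyl chloride F1, made from 21 as above. Metal‑templated Friedel–Crafts acylation at the free ortho carbon, with loss of the Lewis‑acid‑labile SEM acetal on work‑up, should give 6‑ethyl‑4‑hydroxy‑3‑{[4‑hydroxy‑6‑methoxy‑5‑[(2R)‑2‑methylbutanoyl]‑3‑(3‑methylbut‑2‑en‑1‑yl)‑2‑(triisopropylsilyloxy)phenyl]methyl}‑5‑methyl‑2H‑pyran‑2‑one F5. Bu4NF/AcOH then removes the TIPS group to give 24.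

3. Step 2 (Michael addition). The pyranone anion is a weak nucleophile and the acrylamide a weak acceptor, so the conjugate addition may stall or revert on heating. Fallback, setting out from pyranone 3 and coming back at amide 5: a far stronger acceptor is used and the amide is made afterwards. Pyranone 3, aqueous formaldehyde and Meldrum's acid (cat. L‑proline, EtOH, then reflux) should undergo Knoevenagel condensation, Michael addition and decarboxylative lactonisation to the enol lactone 7‑ethyl‑8‑methyl‑3,4‑dihydro‑2H,5H‑pyrano[4,3‑b]pyran‑2,5‑dione F6. This activated ester is opened at its enol‑ester carbonyl by MeNHOMe·HCl/iPr2NEt (CH2Cl2, 20 °C), giving 5.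

**Further compounds**

F1 | step 7 | (R)‑2‑methylbutanoyl chloride | CC[C@@H](C)C(Cl)=O
F2 | step 7 | (2R)‑1‑(2,4‑dihydroxy‑6‑methoxyphenyl)‑2‑methylbutan‑1‑one | CC[C@@H](C)C(=O)c1c(O)cc(O)cc1OC
F3 | step 7 | (2R)‑1‑[2,4‑dihydroxy‑6‑methoxy‑3‑(3‑methylbut‑2‑en‑1‑yl)phenyl]‑2‑methylbutan‑1‑one | CC[C@@H](C)C(=O)c1c(O)c(CC=C(C)C)c(O)cc1OC
F4 | step 7 | 3‑[(dimethylamino)methyl]‑6‑ethyl‑4‑hydroxy‑5‑methyl‑2H‑pyran‑2‑one | CCc1oc(=O)c(CN(C)C)c(O)c1C
F5 | step 9 | 6‑ethyl‑4‑hydroxy‑3‑{[4‑hydroxy‑6‑methoxy‑5‑[(2R)‑2‑methylbutanoyl]‑3‑(3‑methylbut‑2‑en‑1‑yl)‑2‑(triisopropylsilyloxy)phenyl]methyl}‑5‑methyl‑2H‑pyran‑2‑one | CCc1oc(=O)c(Cc2c(O[Si](C(C)C)(C(C)C)C(C)C)c(CC=C(C)C)c(O)c(C(=O)[C@H](C)CC)c2OC)c(O)c1C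
F6 | step 2 | 7‑ethyl‑8‑methyl‑3,4‑dihydro‑2H,5H‑pyrano[4,3‑b]pyran‑2,5‑dione | CCc1oc(=O)c2CCC(=O)Oc2c1C
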